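Each set-up holds the same amounts, 0.10 M of Z and 0.100 M of G. They differ in how the two meet.

| flask | Z | G | remark | time |
|---|---|---|---|---|
| gamma | 0.10 M | 0.10 M | run made earlier |  |
| alpha | 0.10 M | 0.050 M | run made earlier |  |
| beta | 0.10 M | 0.075 M | run made earlier |  |
| blue | 0.10 M | 0.100 M (fed, over 1.20 h) | all but G at the start; G goes in evenly over 1.20 h, the run ends at 1.5 h | 1.5 h |
| violet | 0.10 M | 0.100 M | a closed flask charged with all of it at once and left for 1.5 h | 1.5 h |
| ochre | 0.10 M | 0.100 M | one stirred flow tank at steady state, fed with the mixture as stated, mean residence time 1.5 h |  |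
| green | 0.10 M (fed, over 1.20 h) | 0.100 M | a stirred flask in which Z is dosed at a steady rate over 1.20 h without added volume, worked up at 1.5 h | 1.5 h |

| run | time / min | L / % |
|---|---|---|
| gamma | 5.00 | 9.2 |
| gamma | 15.0 | 14.5 |
| gamma | 25.0 | 17.7 |
| gamma | 40.0 | 21.0 |
| gamma | 50.0 | 21.4 |
| alpha | 20.0 | 11.3 |
| alpha | 40.0 | 14.7 |
| alpha | 50.0 | 15.1 |
| alpha | 80.0 | 17.5 |
| alpha | 90.0 | 16.6 |
| beta | 8.00 | 7.9 |
| beta | 15.0 | 12.0 |
| beta | 25.0 | 15.2 |
| beta | 50.0 | 18.1 |
| beta | 90.0 | 19.7 |

(standard deviation of a reading: 0.5 percentage points)

1. order of the set-ups by the amount of L at the outlet or at the end, in percent of the Z put in, highest first (blue / violet / ochre / green)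
2. amount of L at the outlet or at the end, in percent of the Z put in, blue
3. amount of L at the outlet or at the end, in percent of the Z put in, violet
4. amount of L at the outlet or at the end, in percent of the Z put in, ochre
5. amount of L at the outlet or at the end, in percent of the Z put in, green

- the stated concentrations are those of everything mixed, before any reaction; amounts are the same in each set-up
- the earlier runs were read with a standard deviation of 0.5 percentage points
- the feed brings no volume worth counting
- the earlier runs were made in a closed, stirred flask

We read rates, in parts of the Z charged per minute, and take the rate to go with c_Z times c_G. The gamma run has the same charge as violet, and its rate falls like this: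

start rate = 9.2% / 5.00 min = 0.0184 min⁻¹

late rate, 25.0 min to 50.0 min = 0.00148 min⁻¹

whole slowing = 12.4

We count reacted Z as L, so Z left near 40.0 min is 79.0%, which is a slowing of 1.27. The remaining factor, as read, is 9.82, and on this rate law we give it to G, so in the gamma run the loss of G slows the rate more than the loss of Z.

G gauge = late rate / (start rate × Z left) = 10.2%

The G gauge is the rate per Z left as a share of the start rate, and on that rate law it is our reading of the part of the G charge still working. G is thus the limiting reagent in the gamma run, with the gauge below the Z left. Adding the gain of the beta run from 50.0 min to 90.0 min to the last gamma reading, we commit to 23.0% for violet.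

The forecast gives blue 35%, violet 22%, ochre 29% and green 10%, ranked blue > ochre > violet > green; for blue its ground is that “low G favours L”.

The flask gives blue > violet > ochre > green: blue 25.6%, violet 22.5%, ochre 19.4%, green 10.8%.

    Z + G → L (k = 0.211 M⁻¹ min⁻¹)
    2 G → D (k = 0.511 M⁻¹ min⁻¹)
    2 Z → J (k = 4.69 × 10⁻⁴ M⁻¹ min⁻¹)
    G + L → X (k = 0.218 M⁻¹ min⁻¹)
    L ⇌ E (K = 0.106, k = 0.00166 min⁻¹)

Blue stands 9.4 percentage points below the forecast, and with G + L → X struck out, blue gives 32.7%. We put the gauge on the last stretch of blue, after the feed ends, counting L and X together and dividing by the Z left at the end: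

G gauge, blue = 21.5%

Over that stretch, G in blue fell from 28.1% to 13.7% of its charge.

(The earlier runs and the new flask were generated by integration with constants of no real substance; scatter was added.)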